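The central dihydropyran (ring A) is made of O-4 and C-3 of quinolone A, the O–CH, the ring-fusion CH and the CH that carries the 2-methylprop-1-enyl group. The route opens this ring as a cationic oxa-Povarov [4+2]. An O-(2-quinolon-4-yl) oxocarbenium ion, tethered through O–CMe2 to quinolone B, is attacked by the proximal carbon of a (1E)-4-methylpenta-1,3-dienyl group on C-3 of quinolone B. The resulting 1,1-dimethylallyl cation alkylates the nucleophilic C-3 of quinolone A. One operation thus closes rings B and A and sets all three stereocentres under a chiral Brønsted acid. The precursor is an acyclic α-acetoxy ether joining two 1-methylquinolin-2-ones.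

Key step: step 7

Naming: quinolone A is the 1-methylquinolin-2-one whose O-4 and C-3 lie in ring A; quinolone B is the one fused to ring B, the 2,2-dimethyl-dihydropyran. C-a is the CH bearing the 2-methylprop-1-enyl group, C-b the ring-fusion CH bonded to C-3 of quinolone B, C-c the ring-fusion O–CH. The target is (C-a R; C-b S; C-c S), with H on C-b and C-c cis and H on C-a trans to H on C-b.

The sense of asymmetric induction of the chiral acid in step 7 cannot be predicted with certainty and is to be established on the first run.

Step 1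
Reactants: 1 4-hydroxy-1-methylquinolin-2(1H)-one
Product: 3 4-chloro-1-methyl-2-oxo-1,2-dihydroquinoline-3-carbaldehyde, via iminium chloride 2 (not isolated)
Conditions: POCl3, DMF, 0 °C → 70 °C; then ice-water
Reagents that add atoms: N,N-dimethylformamide CN(C)C=O; phosphoryl chloride O=P(Cl)(Cl)Cl; water O
Why: Vilsmeier–Haack chloroformylation, in which the chloroiminium reagent formylates the enolic C-3 and the vinylogous acid OH is exchanged for chloride, as is typical of 4-hydroxy-2-quinolones; no stereocentre is formed.

Step 2
Reactants: 3 4-chloro-1-methyl-2-oxo-1,2-dihydroquinoline-3-carbaldehyde; 4 methyl 2-hydroxy-2-methylpropanoate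
Product: 5 methyl 2-[(3-formyl-1-methyl-2-oxo-1,2-dihydroquinolin-4-yl)oxy]-2-methylpropanoate
Conditions: 4, NaH, THF, 0 °C; then 3, 0 °C → rt
Reagents that add atoms: none
Why: Addition–elimination (SNAr-type substitution at a β-chloro enal) by the tertiary sodium alkoxide at C-4, which the ortho formyl group activates; the alkoxide has no α-hydrogen and no stereocentre is formed.

Step 3
Reactants: 5 methyl 2-[(3-formyl-1-methyl-2-oxo-1,2-dihydroquinolin-4-yl)oxy]-2-methylpropanoate; 6 (3-methylbut-2-en-1-yl)triphenylphosphonium bromide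
Product: 8 methyl 2-methyl-2-({1-methyl-3-[(1E)-4-methylpenta-1,3-dien-1-yl]-2-oxo-1,2-dihydroquinolin-4-yl}oxy)propanoate, via Z-diene ester 7 (not isolated)
Conditions: 6, NaN(SiMe3)2, THF, −78 → 0 °C; then 5, −78 °C → rt; then I2 (5 mol %), CH2Cl2, daylight, rt
Reagents that add atoms: none
Why: Wittig olefination with the semi-stabilised allylic ylide should give the new C=C bond as an E/Z mixture, and iodine-catalysed isomerisation should converge it to the thermodynamically preferred (1E)-diene; the terminal trisubstituted double bond has no geometry to control.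

Step 4
Reactants: 8 methyl 2-methyl-2-({1-methyl-3-[(1E)-4-methylpenta-1,3-dien-1-yl]-2-oxo-1,2-dihydroquinolin-4-yl}oxy)propanoate
Product: 9 2-methyl-2-({1-methyl-3-[(1E)-4-methylpenta-1,3-dien-1-yl]-2-oxo-1,2-dihydroquinolin-4-yl}oxy)propanoic acid
Conditions: LiOH·H2O, THF/MeOH/H2O, rt; then cold 1 M HCl to pH 3
Reagents that add atoms: lithium hydroxide [Li+].[OH-]
Why: Saponification of the methyl ester; the 4-alkoxyquinolone ether and the diene should be inert to aqueous hydroxide at room temperature, and no stereocentre is involved.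

Step 5
Reactants: 9 2-methyl-2-({1-methyl-3-[(1E)-4-methylpenta-1,3-dien-1-yl]-2-oxo-1,2-dihydroquinolin-4-yl}oxy)propanoic acid; 1 4-hydroxy-1-methylquinolin-2(1H)-one
Product: 11 1-methyl-2-oxo-1,2-dihydroquinolin-4-yl 2-methyl-2-({1-methyl-3-[(1E)-4-methylpenta-1,3-dien-1-yl]-2-oxo-1,2-dihydroquinolin-4-yl}oxy)propanoate, via acid chloride 10 (not isolated)
Conditions: 1-chloro-N,N,2-trimethylprop-1-en-1-amine, CH2Cl2, 0 °C → rt; then 1, Et3N, CH2Cl2, −20 → 0 °C
Reagents that add atoms: none
Why: Acid chloride formation under neutral conditions spares the acid-sensitive diene, and base-mediated acylation of the vinylogous acid 1 is kinetically O-selective (esterification via acyl chloride); low temperature and the absence of a nucleophilic catalyst suppress O-to-C acyl migration.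

Step 6
Reactants: 11 1-methyl-2-oxo-1,2-dihydroquinolin-4-yl 2-methyl-2-({1-methyl-3-[(1E)-4-methylpenta-1,3-dien-1-yl]-2-oxo-1,2-dihydroquinolin-4-yl}oxy)propanoate
Product: 13 racemic 2-methyl-2-({1-methyl-3-[(1E)-4-methylpenta-1,3-dien-1-yl]-2-oxo-1,2-dihydroquinolin-4-yl}oxy)-1-[(1-methyl-2-oxo-1,2-dihydroquinolin-4-yl)oxy]propyl acetate, via aluminium hemiacetal 12 (not isolated)
Conditions: i-Bu2AlH, CH2Cl2, −78 °C; then pyridine, DMAP, Ac2O, −78 → −20 °C; aqueous potassium sodium tartrate
Reagents that add atoms: acetic anhydride CC(=O)OC(C)=O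
Why: Reductive acetylation of an ester: hydride addition at −78 °C gives a tetrahedral aluminium hemiacetal that is acetylated in situ before it collapses, and the two lactam carbonyls are far less electrophilic than the enol ester; the acetal centre forms as a racemate, which does not matter because it is ionised in step 7.

Step 7
Reactants: 13 racemic 2-methyl-2-({1-methyl-3-[(1E)-4-methylpenta-1,3-dien-1-yl]-2-oxo-1,2-dihydroquinolin-4-yl}oxy)-1-[(1-methyl-2-oxo-1,2-dihydroquinolin-4-yl)oxy]propyl acetate
Product: 16 target CNP0107253.2 (C-a R; C-b S; C-c S; cis ring fusion), via oxocarbenium ion 14 (not isolated), via allyl cation 15 (not isolated)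
Conditions: imidodiphosphorimidate acid HN[P(=NSO2CF3)(O2Ar)]2, O2Ar = 3,3'-bis[3,5-bis(trifluoromethyl)phenyl]-1,1'-binaphthalene-2,2'-diolate (5 mol %, the enantiomer of the acid that furnishes 16), CHCl3, −40 → 0 °C
Reagents that add atoms: none
Why: Proposed new method: the confined chiral acid should protonate the acetoxy group of 13 and expel acetic acid to give the (E)-O-quinolonyl oxocarbenium ion 14 paired with the chiral anion; the diene carbon on quinolone B (future C-b) attacks the oxocarbenium carbon (future C-c), and the 1,1-dimethylallyl cation 15 is captured at its secondary terminus (C-a) by C-3 of quinolone A, which then loses its proton to the anion, so that the cationic 2-oxadiene C-3=C-4–O+=CH of quinolone A and the proximal diene double bond are joined in a stepwise formal [4+2]. The closest known reaction types are the Lewis-acid oxa-Povarov reaction of aryl oxocarbenium ions with alkenes, Prins/Friedel–Crafts cascades and asymmetric Prins cyclisations under confined chiral Brønsted acids; new here are the 4-quinolonyloxy oxocarbenium ion, the diene relay and counter-anion control of this cascade. Ring B closes first by a 6-exo Prins attack in which both the C=O+ and the C=C bond stay outside the new ring, and ring A closes second by a 6-endo Friedel–Crafts attack of the enol-ether double bond of quinolone A on the allyl cation. The absolute configuration at C-b and C-c is set in the first C–C bond formation by the chiral anion, their cis relationship by the endo (tether-folded) transition state of the (E)-oxocarbenium ion, and the trans relationship of the 2-methylprop-1-enyl group at C-a to quinolone B by the (E)-alkene geometry together with pseudo-equatorial closure of ring A. The step needs loss of acetate instead of the quinolonyloxy group, attack at the diene carbon next to quinolone B and closure at the secondary allyl terminus; these should be secured by the better stabilisation of a quinolonyloxy cation than of an acyloxy cation, by the six-membered tether and the tertiary allyl cation that only proximal attack creates, and by the preference for a six- over an eight-membered ring.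

Compound list
1 | 4-hydroxy-1-methylquinolin-2(1H)-one | Cn1c(=O)cc(O)c2ccccc21 | starting material
2 | N-[(4-chloro-1-methyl-2-oxo-1,2-dihydroquinolin-3-yl)methylidene]-N-methylmethanaminium chloride | C[N+](C)=Cc1c(Cl)c2ccccc2n(C)c1=O.[Cl-] | intermediate (not isolated)
3 | 4-chloro-1-methyl-2-oxo-1,2-dihydroquinoline-3-carbaldehyde | O=Cc1c(Cl)c2ccccc2n(C)c1=O | intermediate
4 | methyl 2-hydroxy-2-methylpropanoate | COC(=O)C(C)(C)O | starting material
5 | methyl 2-[(3-formyl-1-methyl-2-oxo-1,2-dihydroquinolin-4-yl)oxy]-2-methylpropanoate | COC(=O)C(C)(C)Oc1c(C=O)c(=O)n(C)c2ccccc12 | intermediate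
6 | (3-methylbut-2-en-1-yl)triphenylphosphonium bromide | CC(C)=CC[P+](c1ccccc1)(c1ccccc1)c1ccccc1.[Br-] | starting material
7 | methyl 2-methyl-2-({1-methyl-3-[(1Z)-4-methylpenta-1,3-dien-1-yl]-2-oxo-1,2-dihydroquinolin-4-yl}oxy)propanoate | COC(=O)C(C)(C)Oc1c(/C=C\C=C(C)C)c(=O)n(C)c2ccccc12 | intermediate (not isolated)
8 | methyl 2-methyl-2-({1-methyl-3-[(1E)-4-methylpenta-1,3-dien-1-yl]-2-oxo-1,2-dihydroquinolin-4-yl}oxy)propanoate | COC(=O)C(C)(C)Oc1c(/C=C/C=C(C)C)c(=O)n(C)c2ccccc12 | intermediate
9 | 2-methyl-2-({1-methyl-3-[(1E)-4-methylpenta-1,3-dien-1-yl]-2-oxo-1,2-dihydroquinolin-4-yl}oxy)propanoic acid | OC(=O)C(C)(C)Oc1c(/C=C/C=C(C)C)c(=O)n(C)c2ccccc12 | intermediate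
10 | 2-methyl-2-({1-methyl-3-[(1E)-4-methylpenta-1,3-dien-1-yl]-2-oxo-1,2-dihydroquinolin-4-yl}oxy)propanoyl chloride | ClC(=O)C(C)(C)Oc1c(/C=C/C=C(C)C)c(=O)n(C)c2ccccc12 | intermediate (not isolated)
11 | 1-methyl-2-oxo-1,2-dihydroquinolin-4-yl 2-methyl-2-({1-methyl-3-[(1E)-4-methylpenta-1,3-dien-1-yl]-2-oxo-1,2-dihydroquinolin-4-yl}oxy)propanoate | Cn1c(=O)cc(OC(=O)C(C)(C)Oc2c(/C=C/C=C(C)C)c(=O)n(C)c3ccccc23)c2ccccc21 | intermediate
12 | diisobutylaluminium alkoxide of the hemiacetal of 11 (racemic at the hemiacetal carbon) | CC(C)C[Al](CC(C)C)OC(Oc1cc(=O)n(C)c2ccccc12)C(C)(C)Oc1c(/C=C/C=C(C)C)c(=O)n(C)c2ccccc12 | intermediate (not isolated)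
13 | 2-methyl-2-({1-methyl-3-[(1E)-4-methylpenta-1,3-dien-1-yl]-2-oxo-1,2-dihydroquinolin-4-yl}oxy)-1-[(1-methyl-2-oxo-1,2-dihydroquinolin-4-yl)oxy]propyl acetate (racemic at the acetal carbon) | CC(=O)OC(Oc1cc(=O)n(C)c2ccccc12)C(C)(C)Oc1c(/C=C/C=C(C)C)c(=O)n(C)c2ccccc12 | intermediate
14 | (E)-O-(1-methyl-2-oxo-1,2-dihydroquinolin-4-yl) oxocarbenium ion of the 2-aryloxy-2-methylpropanal, as its ion pair with the chiral anion | Cn1c(=O)cc(/[O+]=C/C(C)(C)Oc2c(/C=C/C=C(C)C)c(=O)n(C)c3ccccc23)c2ccccc21 | intermediate (not isolated)
15 | ring-B-closed 1,1-dimethylallyl cation, C-b and C-c configured as in 16, drawn as its tertiary resonance form | C[C+](C)/C=C/[C@@H]1[C@H](Oc2cc(=O)n(C)c3ccccc23)C(C)(C)Oc2c1c(=O)n(C)c1ccccc21 | intermediate (not isolated)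
16 | CNP0107253.2, cis-fused bis(pyranoquinolinone) with C-a R, C-b S, C-c S | CC(C)=C[C@H]1c2c(c3ccccc3n(C)c2=O)O[C@H]2[C@@H]1c1c(c3ccccc3n(C)c1=O)OC2(C)C | target

Total steps: 7. Longest linear sequence: 7 steps (1 → 3 → 5 → 8 → 9 → 11 → 13 → 16).

Steps most likely to fail

Step 7. The process at risk is the ionisation itself and its control. The lactam carbonyl of quinolone A is the most basic site, so the quinolonyloxy group may depart instead of acetate. The acid may be sequestered by the two lactam carbonyls or may protonate the diene. The ion pair may show poor facial discrimination, or close through the exo transition state to the trans-fused isomer. The fallback uses known chemistry, sets out from 1 and comes back at 16. Condensation of 1 with 3-methylbut-2-enal (pyridine, MgSO4, 100 °C; Knoevenagel condensation followed by oxa-6π electrocyclisation) should give N-methylflindersine F1. Heating F1 at about 200 °C in a sealed tube should open part of it by retro-6π electrocyclisation to the ring-opened quinone methide F2. The 1-oxadiene of F2 should add to the pyran double bond of a second molecule of F1 in a hetero-Diels–Alder dimerisation, a known reaction type for 2,2-dimethylpyrano-fused quinolinones. This forms the C-a–C-b bond and the O–C-c bond and should give cis-fused racemic dimers. Racemic 16 would be separated from its diastereomers by chromatography and resolved by preparative HPLC on a chiral stationary phase, which removes the enantiomer of the target F3.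

Step 6. The aluminium hemiacetal may collapse with expulsion of the quinolonate before it is acetylated, which would lead to over-reduction to the primary alcohol, and hydride may also attack a lactam carbonyl. The fallback sets out from 8 and comes back at 13, replacing steps 4 to 6. Reduction of 8 with i-Bu2AlH (toluene, −78 °C) should give the 2-aryloxy-2-methylpropanal F4. Addition of acetyl chloride across the aldehyde (catalytic ZnCl2, CH2Cl2, −20 °C) should give the 1-chloroalkyl acetate F5. Koenigs–Knorr-type O-alkylation of 1 with F5 (Ag2CO3, toluene, 4 Å molecular sieves) should then give 13.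

Step 2. Addition–elimination by the hindered tertiary alkoxide may be slow, so that attack at the formyl group, self-condensation of the hydroxy ester or hydrolysis of the vinylogous acid chloride competes. The fallback sets out from 1 and comes back at 8, bypassing steps 1 to 3. O-Alkylation of 1 with methyl 2-bromo-2-methylpropanoate (Cs2CO3, DMF, 60 °C) should give the ether ester F6. Iodination at C-3 with N-iodosuccinimide (MeCN, rt) should give the iodide F7. Mizoroki–Heck coupling of F7 with 4-methylpenta-1,3-diene (Pd(OAc)2, P(o-tolyl)3, Et3N, DMF, 80 °C) should give the (1E)-diene 8.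

Further compounds
F1 | step 7 | N-methylflindersine (2,2,6-trimethyl-2H-pyrano[3,2-c]quinolin-5(6H)-one) | CC1(C)C=Cc2c(O1)c1ccccc1n(C)c2=O
F2 | step 7 | 1-methyl-3-(3-methylbut-2-en-1-ylidene)quinoline-2,4(1H,3H)-dione (ring-opened quinone methide) | CC(C)=C/C=C1/C(=O)N(C)c2ccccc2C1=O
F3 | step 7 | enantiomer of 16 (C-a S, C-b R, C-c R) | CC(C)=C[C@@H]1c2c(c3ccccc3n(C)c2=O)O[C@@H]2[C@H]1c1c(c3ccccc3n(C)c1=O)OC2(C)C
F4 | step 6 | 2-methyl-2-({1-methyl-3-[(1E)-4-methylpenta-1,3-dien-1-yl]-2-oxo-1,2-dihydroquinolin-4-yl}oxy)propanal | O=CC(C)(C)Oc1c(/C=C/C=C(C)C)c(=O)n(C)c2ccccc12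
F5 | step 6 | 1-chloro-2-methyl-2-({1-methyl-3-[(1E)-4-methylpenta-1,3-dien-1-yl]-2-oxo-1,2-dihydroquinolin-4-yl}oxy)propyl acetate | CC(=O)OC(Cl)C(C)(C)Oc1c(/C=C/C=C(C)C)c(=O)n(C)c2ccccc12
F6 | step 2 | methyl 2-methyl-2-[(1-methyl-2-oxo-1,2-dihydroquinolin-4-yl)oxy]propanoate | COC(=O)C(C)(C)Oc1cc(=O)n(C)c2ccccc12
F7 | step 2 | methyl 2-[(3-iodo-1-methyl-2-oxo-1,2-dihydroquinolin-4-yl)oxy]-2-methylpropanoate | COC(=O)C(C)(C)Oc1c(I)c(=O)n(C)c2ccccc12
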